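**Retrosynthetic overview**

Numbering of the carbocycle: C1 = C(OH)(butenoyl), C5 = CH–O‑acyl, C6 = lactone O–CH, C7 = lactone ring‑fusion CH, C8 = CH2, C9 = CH(OH), C10 = CH(CH3); C11/C12/C13 = lactone α‑carbon, carbonyl, exocyclic CH2.
1. The butenoyl C3=C4 comes from cross‑metathesis; the γ‑lactone is the last ring, closed by a carboxyl that displaces a C6–O–C9 oxygen bridge at C6 with inversion, so the bridge oxygen remains as the C9 hydroxyl.
2. In the bridged ketone the other centres are set from the open exo face: acyl‑anion addition to C1=O, hydroxylation at C5, hydrogenation at C7; C10 settles equatorial.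
3. Key disconnection C5–C6 and C9–C10: (4+3) cycloaddition of a 3‑substituted furan (C6–C7–C8–C9 plus the bridge oxygen) with a 2‑oxyallyl cation (C5–C1–C10); it closes the seven‑membered carbocycle and the oxygen bridge first, in one operation.
4. Enabling feature: oxygen on C6 and on C9, 1,4 across C7–C8 (a masked furan), facing the three‑carbon arc C5–C1–C10 whose central carbon carries oxygen (a masked 2‑oxyallyl cation).

Key step: step 4

Assumptions: (a) 1, 2, 5, 12, 14, 18 and 24 are taken as commercial. (b) The facial sense induced by the diphenyldioxolane group in step 4 is not assigned in advance; whichever enantiomer of diol 1 is needed, everything from compound 8 on is unchanged. "Exo" means the side of the oxygen bridge, "endo" the side of the ketone bridge.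

Step 1
Reactants: 1 threo-1,2-diphenylethane-1,2-diol, using the enantiomer that gives the (1R,5R) bridgeheads of 7; 2 3,3-dimethoxybutan-2-one
Product: 3 1-(2-methyl-trans-4,5-diphenyl-1,3-dioxolan-2-yl)ethan-1-one
Conditions: p-TsOH·H2O (cat.), toluene, 60 °C, reduced pressure (MeOH removed)
Reagents that add atoms: none
Why: Acid‑catalysed transketalisation; the diol is C2‑symmetric, so the ketal carbon is not a stereocentre and one compound should result.

Step 2
Reactants: 3 1-(2-methyl-trans-4,5-diphenyl-1,3-dioxolan-2-yl)ethan-1-one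
Product: 4 triethyl{[1-(2-methyl-trans-4,5-diphenyl-1,3-dioxolan-2-yl)ethenyl]oxy}silane
Conditions: TESOTf, Et3N, Et2O, 0 °C
Reagents that add atoms: triethylsilyl trifluoromethanesulfonate, CC[Si](CC)(CC)OS(=O)(=O)C(F)(F)F
Why: Soft enolisation and O‑silylation of a methyl ketone whose other α‑carbon is fully substituted, so only one silyl enol ether can form.

Step 3
Reactants: 5 2-(furan-3-yl)acetic acid
Product: 6 tert-butyl 2-(furan-3-yl)acetate
Conditions: Boc2O, DMAP (cat.), t-BuOH, 40 °C
Reagents that add atoms: di-tert-butyl dicarbonate, CC(C)(C)OC(=O)OC(=O)OC(C)(C)C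
Why: Esterification through the mixed carbonic anhydride; the tert‑butyl ester is chosen because it resists organolithium reagents and later leaves as isobutene.

Step 4
Reactants: 4 triethyl{[1-(2-methyl-trans-4,5-diphenyl-1,3-dioxolan-2-yl)ethenyl]oxy}silane; 6 tert-butyl 2-(furan-3-yl)acetate
Product: 7 tert-butyl 2-[(1R,2S,5R)-2-{threo-1,2-diphenyl-2-[(triethylsilyl)oxy]ethoxy}-2-methyl-3-oxo-8-oxabicyclo[3.2.1]oct-6-en-6-yl]acetate
Conditions: TESOTf (0.2 equiv), 6 (3 equiv), CH2Cl2, −78 °C; Et3N quench
Reagents that add atoms: none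
Why: The silyl triflate opens the dioxolane of 4 to a 1‑alkoxy‑1‑methyl‑2‑(silyloxy)allyl cation, which adds across the two α‑carbons of furan 6 in a (4+3) cycloaddition (allyl cation 2π, furan 4π); the closest known reaction type is the silyl‑triflate‑promoted (4+3) cycloaddition of silyl enol ethers of α‑keto acetals with furans, including variants that carry a chiral 1‑arylalkoxy group on the cation. The same two bonds close the seven‑membered carbocycle and the oxygen‑bridged pyranone ring; if the reaction is stepwise, C5–C6 forms first by attack of the furan α‑carbon next to the side chain on the CH2 terminus, and C9–C10 follows by capture of the furan‑derived oxocarbenium ion by the silyl enol ether carbon (7‑exo‑trig for the carbocycle, 6‑endo‑trig for the pyranone ring). The bridgehead centres C6 and C9 are necessarily cis because both bonds form on one face of the planar furan, and their absolute configuration is set by the face of the cation left open by the benzylic stereocentres of the alkoxy group; the configuration at C10 (drawn with the alkoxy group anti to the bridge) is of no consequence because step 5 removes that group. The step needs regioselectivity, and both electronics (the alkyl‑flanked furan α‑carbon is the more nucleophilic, the cation terminus remote from the alkoxy donor the softer electrophile) and sterics (the fully substituted terminus goes to the unhindered remote α‑carbon) point the same way. It also needs facial selectivity; because the auxiliary is enantiopure, adducts from the other face are diastereomers and should be separable by chromatography at this stage.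

Step 5
Reactants: 7 tert-butyl 2-[(1R,2S,5R)-2-{threo-1,2-diphenyl-2-[(triethylsilyl)oxy]ethoxy}-2-methyl-3-oxo-8-oxabicyclo[3.2.1]oct-6-en-6-yl]acetate
Product: 8 tert-butyl 2-[(1R,2S,5R)-2-methyl-3-oxo-8-oxabicyclo[3.2.1]oct-6-en-6-yl]acetate
Conditions: SmI2 (2.5 equiv), THF–MeOH, −78 °C
Reagents that add atoms: none
Why: Reductive cleavage of an α‑alkoxy ketone by SmI2 gives the samarium enolate, whose protonation from the exo face (also the thermodynamic outcome) should leave the C10 methyl equatorial, anti to the oxygen bridge.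

Step 6
Reactants: 8 tert-butyl 2-[(1R,2S,5R)-2-methyl-3-oxo-8-oxabicyclo[3.2.1]oct-6-en-6-yl]acetate
Product: 9 tert-butyl 2-[(1R,2S,5R,6S)-2-methyl-3-oxo-8-oxabicyclo[3.2.1]octan-6-yl]acetate
Conditions: H2 (1 atm), 10% Pd/C, EtOAc, 23 °C
Reagents that add atoms: none
Why: Heterogeneous hydrogenation of the bicyclic alkene from the exo face (the endo face is covered by the ketone bridge) should put hydrogen exo at C7 and the acetate arm endo, cis to the later lactone oxygen.

Step 7
Reactants: 9 tert-butyl 2-[(1R,2S,5R,6S)-2-methyl-3-oxo-8-oxabicyclo[3.2.1]octan-6-yl]acetate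
Product: 11 tert-butyl 2-[(1R,2S,4S,5S,6S)-4-hydroxy-2-methyl-3-oxo-8-oxabicyclo[3.2.1]octan-6-yl]acetate, via silyl enol ether 10 (not isolated)
Conditions: LiN(iPr)2 (1.05 equiv), Me3SiCl, THF, −78 °C; then mCPBA, NaHCO3, CH2Cl2, 0 °C; then citric acid, MeOH–H2O
Reagents that add atoms: 3-chloroperbenzoic acid, OOC(=O)c1cccc(Cl)c1; chlorotrimethylsilane, C[Si](C)(C)Cl (silicon stays only in 10)
Why: Kinetic deprotonation at the CH2 α‑carbon (C5) rather than the methyl‑bearing C10, then Rubottom oxidation; the peracid should attack the silyl enol ether from the exo face, so the new C5–O bond is axial and syn to the oxygen bridge.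

Step 8
Reactants: 11 tert-butyl 2-[(1R,2S,4S,5S,6S)-4-hydroxy-2-methyl-3-oxo-8-oxabicyclo[3.2.1]octan-6-yl]acetate; 12 methoxyallene (1-methoxypropa-1,2-diene)
Product: 13 tert-butyl 2-[(1R,2S,3S,4S,5S,6S)-3,4-dihydroxy-3-(1-methoxypropa-1,2-dien-1-yl)-2-methyl-8-oxabicyclo[3.2.1]octan-6-yl]acetate
Conditions: 12 (3.3 equiv), n-BuLi (3.0 equiv), THF, −78 °C; then 11, −78 → −40 °C; NaHCO3 aq.
Reagents that add atoms: methoxyallene (12), COC=C=C
Why: 1,2‑Addition of 1‑lithio‑1‑methoxyallene, a small linear acyl‑anion equivalent (one equivalent is spent on the C5 hydroxyl), from the exo face of the bridged ketone, the endo face being blocked by the two‑carbon bridge and its endo side chain; this should set C1 with the hydroxyl endo (cis to the C10 methyl) and the carbon substituent exo.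

Step 9
Reactants: 13 tert-butyl 2-[(1R,2S,3S,4S,5S,6S)-3,4-dihydroxy-3-(1-methoxypropa-1,2-dien-1-yl)-2-methyl-8-oxabicyclo[3.2.1]octan-6-yl]acetate; 14 Eschenmoser's salt (N,N-dimethylmethyleneiminium iodide)
Product: 17 tert-butyl 2-[(1R,2S,3S,4S,5S,6S)-3,4-dihydroxy-3-(1-methoxypropa-1,2-dien-1-yl)-2-methyl-8-oxabicyclo[3.2.1]octan-6-yl]prop-2-enoate, via Mannich base 15 (not isolated), via methiodide 16 (not isolated)
Conditions: LiN(iPr)2 (3.3 equiv), THF, −78 °C; 14, −78 → 0 °C; then MeI, MeOH, 23 °C; then DBU, CH2Cl2, 23 °C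
Reagents that add atoms: Eschenmoser's salt (14), C[N+](C)=C.[I-]; iodomethane, CI (carbon stays only in 16)
Why: Mannich reaction of the tert‑butyl ester lithium enolate (the two hydroxyls ride as lithium alkoxides, the allenyl ether has no acidic hydrogen), then quaternisation and E1cB elimination to the acrylate; the transient C11 centre (epimer mixture in 15 and 16) is destroyed and no ring stereocentre is touched.

Step 10
Reactants: 17 tert-butyl 2-[(1R,2S,3S,4S,5S,6S)-3,4-dihydroxy-3-(1-methoxypropa-1,2-dien-1-yl)-2-methyl-8-oxabicyclo[3.2.1]octan-6-yl]prop-2-enoate; 18 (2S)-2-methylbutanoic acid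
Product: 19 tert-butyl 2-[(1R,2S,3S,4S,5S,6S)-3-hydroxy-3-(1-methoxypropa-1,2-dien-1-yl)-2-methyl-4-{[(2S)-2-methylbutanoyl]oxy}-8-oxabicyclo[3.2.1]octan-6-yl]prop-2-enoate
Conditions: 18, EDC·HCl, DMAP, CH2Cl2, 0 → 23 °C
Reagents that add atoms: (2S)-2-methylbutanoic acid (18), CC[C@H](C)C(=O)O
Why: Steglich esterification should acylate only the secondary C5 hydroxyl (the C1 hydroxyl is tertiary, the C9 oxygen is still tied up in the bridge), without enolising the (S) centre of the acid.

Step 11
Reactants: 19 tert-butyl 2-[(1R,2S,3S,4S,5S,6S)-3-hydroxy-3-(1-methoxypropa-1,2-dien-1-yl)-2-methyl-4-{[(2S)-2-methylbutanoyl]oxy}-8-oxabicyclo[3.2.1]octan-6-yl]prop-2-enoate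
Product: 20 tert-butyl 2-[(1R,2S,3S,4S,5S,6S)-3-hydroxy-2-methyl-4-{[(2S)-2-methylbutanoyl]oxy}-3-(prop-2-enoyl)-8-oxabicyclo[3.2.1]octan-6-yl]prop-2-enoate
Conditions: 0.5 M HCl aq., THF, 0 °C
Reagents that add atoms: water, O
Why: Hydrolysis of the 1‑methoxyallene (protonation at the central allene carbon, hydration of the oxocarbenium ion, loss of methanol) unmasks the α'‑hydroxy vinyl ketone, and dilute acid at 0 °C should spare the tert‑butyl acrylate.

Step 12
Reactants: 20 tert-butyl 2-[(1R,2S,3S,4S,5S,6S)-3-hydroxy-2-methyl-4-{[(2S)-2-methylbutanoyl]oxy}-3-(prop-2-enoyl)-8-oxabicyclo[3.2.1]octan-6-yl]prop-2-enoate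
Product: 23 (3aS,5R,6S,7S,8S,8aR)-5,7-dihydroxy-6-methyl-3-methylidene-2-oxo-7-(prop-2-enoyl)octahydro-2H-cyclohepta[b]furan-8-yl (2S)-2-methylbutanoate, via silyl ester 21 (not isolated), via bis-silyl lactone 22 (not isolated)
Conditions: TMSOTf (4 equiv), 2,6-lutidine (2.2 equiv), CH2Cl2, −78 → 23 °C; then 1 M HCl aq., THF, 0 °C
Reagents that add atoms: trimethylsilyl trifluoromethanesulfonate, C[Si](C)(C)OS(=O)(=O)C(F)(F)F (silicon stays only in 21 and 22)
Why: Proposed new method: TMSOTf first caps the C1 hydroxyl and turns the tert‑butyl acrylate into its silyl ester (21); silylation of the bridge oxygen then makes C6–O a leaving group, and the ester carbonyl oxygen, held on the endo face anti to that bond, should attack C6 in a 5‑exo‑tet SN2 displacement with inversion (silyl transfer from the lactonium ion to triflate closes the cycle), giving the cis‑fused α‑methylene lactone with the C6 oxygen trans to the C5 ester and the bridge oxygen retained on C9; the closest known reaction types are the Lewis‑acid‑promoted acylative cleavage of tetrahydrofurans by carboxylic acid derivatives and the 5‑exo lactonisation of epoxy esters with inversion, and no other nucleophile in the molecule can reach the backside of either bridge carbon.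

Step 13
Reactants: 23 (3aS,5R,6S,7S,8S,8aR)-5,7-dihydroxy-6-methyl-3-methylidene-2-oxo-7-(prop-2-enoyl)octahydro-2H-cyclohepta[b]furan-8-yl (2S)-2-methylbutanoate; 24 (Z)-but-2-ene
Product: 25 (3aS,5R,6S,7S,8S,8aR)-7-[(2E)-but-2-enoyl]-5,7-dihydroxy-6-methyl-3-methylidene-2-oxooctahydro-2H-cyclohepta[b]furan-8-yl (2S)-2-methylbutanoate (CNP0331957.1)
Conditions: 24 (excess), second-generation Hoveyda–Grubbs catalyst (5 mol%), CH2Cl2, 23 °C
Reagents that add atoms: (Z)-but-2-ene (24), C/C=C\C
Why: Olefin cross‑metathesis of the monosubstituted vinyl ketone with 2‑butene should give the (E)‑enone under thermodynamic control, while the 1,1‑disubstituted α‑methylene lactone is a much poorer metathesis partner at room temperature.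

**Compound list**

1 | threo-1,2-diphenylethane-1,2-diol (a single enantiomer; the diol unit is drawn without its configuration here and in 3, 4, 7 and F4) | OC(c1ccccc1)C(O)c1ccccc1 | starting material
2 | 3,3-dimethoxybutan-2-one | CC(=O)C(C)(OC)OC | starting material
3 | 1-(2-methyl-trans-4,5-diphenyl-1,3-dioxolan-2-yl)ethan-1-one | CC(=O)C1(C)OC(c2ccccc2)C(c2ccccc2)O1 | intermediate
4 | triethyl{[1-(2-methyl-trans-4,5-diphenyl-1,3-dioxolan-2-yl)ethenyl]oxy}silane | C=C(O[Si](CC)(CC)CC)C1(C)OC(c2ccccc2)C(c2ccccc2)O1 | intermediate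
5 | 2-(furan-3-yl)acetic acid | OC(=O)Cc1ccoc1 | starting material
6 | tert-butyl 2-(furan-3-yl)acetate | CC(C)(C)OC(=O)Cc1ccoc1 | intermediate
7 | tert-butyl 2-[(1R,2S,5R)-2-{threo-1,2-diphenyl-2-[(triethylsilyl)oxy]ethoxy}-2-methyl-3-oxo-8-oxabicyclo[3.2.1]oct-6-en-6-yl]acetate | O=C1C[C@H]2O[C@H](C=C2CC(=O)OC(C)(C)C)[C@]1(C)OC(c1ccccc1)C(O[Si](CC)(CC)CC)c1ccccc1 | intermediate
8 | tert-butyl 2-[(1R,2S,5R)-2-methyl-3-oxo-8-oxabicyclo[3.2.1]oct-6-en-6-yl]acetate | O=C1C[C@H]2O[C@H](C=C2CC(=O)OC(C)(C)C)[C@@H]1C | intermediate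
9 | tert-butyl 2-[(1R,2S,5R,6S)-2-methyl-3-oxo-8-oxabicyclo[3.2.1]octan-6-yl]acetate | O=C1C[C@H]2O[C@H](C[C@H]2CC(=O)OC(C)(C)C)[C@@H]1C | intermediate
10 | trimethylsilyl enol ether of 9 (O-silylated at the ketone oxygen, double bond from the ketone carbon towards the unsubstituted α-carbon) | C[Si](C)(C)OC1=C[C@H]2O[C@H](C[C@H]2CC(=O)OC(C)(C)C)[C@@H]1C | intermediate
11 | tert-butyl 2-[(1R,2S,4S,5S,6S)-4-hydroxy-2-methyl-3-oxo-8-oxabicyclo[3.2.1]octan-6-yl]acetate | O=C1[C@@H](O)[C@H]2O[C@H](C[C@H]2CC(=O)OC(C)(C)C)[C@@H]1C | intermediate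
12 | methoxyallene (1-methoxypropa-1,2-diene) | COC=C=C | starting material
13 | tert-butyl 2-[(1R,2S,3S,4S,5S,6S)-3,4-dihydroxy-3-(1-methoxypropa-1,2-dien-1-yl)-2-methyl-8-oxabicyclo[3.2.1]octan-6-yl]acetate | C=C=C(OC)[C@@]1(O)[C@@H](O)[C@H]2O[C@H](C[C@H]2CC(=O)OC(C)(C)C)[C@@H]1C | intermediate
14 | Eschenmoser's salt (N,N-dimethylmethyleneiminium iodide) | C[N+](C)=C.[I-] | starting material
15 | Mannich base: 13 with a CH2NMe2 group on the ester α-carbon (both epimers at that carbon) | C=C=C(OC)[C@@]1(O)[C@@H](O)[C@H]2O[C@H](C[C@H]2C(CN(C)C)C(=O)OC(C)(C)C)[C@@H]1C | intermediate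
16 | methiodide of 15 (trimethylammonium iodide, both epimers at the ester α-carbon) | C=C=C(OC)[C@@]1(O)[C@@H](O)[C@H]2O[C@H](C[C@H]2C(C[N+](C)(C)C)C(=O)OC(C)(C)C)[C@@H]1C.[I-] | intermediate
17 | tert-butyl 2-[(1R,2S,3S,4S,5S,6S)-3,4-dihydroxy-3-(1-methoxypropa-1,2-dien-1-yl)-2-methyl-8-oxabicyclo[3.2.1]octan-6-yl]prop-2-enoate | C=C=C(OC)[C@@]1(O)[C@@H](O)[C@H]2O[C@H](C[C@H]2C(=C)C(=O)OC(C)(C)C)[C@@H]1C | intermediate
18 | (2S)-2-methylbutanoic acid | CC[C@H](C)C(=O)O | starting material
19 | tert-butyl 2-[(1R,2S,3S,4S,5S,6S)-3-hydroxy-3-(1-methoxypropa-1,2-dien-1-yl)-2-methyl-4-{[(2S)-2-methylbutanoyl]oxy}-8-oxabicyclo[3.2.1]octan-6-yl]prop-2-enoate | C=C=C(OC)[C@@]1(O)[C@@H](OC(=O)[C@@H](C)CC)[C@H]2O[C@H](C[C@H]2C(=C)C(=O)OC(C)(C)C)[C@@H]1C | intermediate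
20 | tert-butyl 2-[(1R,2S,3S,4S,5S,6S)-3-hydroxy-2-methyl-4-{[(2S)-2-methylbutanoyl]oxy}-3-(prop-2-enoyl)-8-oxabicyclo[3.2.1]octan-6-yl]prop-2-enoate | C=CC(=O)[C@@]1(O)[C@@H](OC(=O)[C@@H](C)CC)[C@H]2O[C@H](C[C@H]2C(=C)C(=O)OC(C)(C)C)[C@@H]1C | intermediate
21 | 20 with the tertiary hydroxyl as its trimethylsilyl ether and the tert-butyl acrylate replaced by the trimethylsilyl acrylate | C=CC(=O)[C@@]1(O[Si](C)(C)C)[C@@H](OC(=O)[C@@H](C)CC)[C@H]2O[C@H](C[C@H]2C(=C)C(=O)O[Si](C)(C)C)[C@@H]1C | intermediate
22 | bis(trimethylsilyl) ether of 23 (both hydroxyls silylated) | C=C1C(=O)O[C@@H]2[C@H]1C[C@@H](O[Si](C)(C)C)[C@H](C)[C@@](O[Si](C)(C)C)(C(=O)C=C)[C@H]2OC(=O)[C@@H](C)CC | intermediate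
23 | (3aS,5R,6S,7S,8S,8aR)-5,7-dihydroxy-6-methyl-3-methylidene-2-oxo-7-(prop-2-enoyl)octahydro-2H-cyclohepta[b]furan-8-yl (2S)-2-methylbutanoate | C=C1C(=O)O[C@@H]2[C@H]1C[C@@H](O)[C@H](C)[C@@](O)(C(=O)C=C)[C@H]2OC(=O)[C@@H](C)CC | intermediate
24 | (Z)-but-2-ene | C/C=C\C | starting material
25 | (3aS,5R,6S,7S,8S,8aR)-7-[(2E)-but-2-enoyl]-5,7-dihydroxy-6-methyl-3-methylidene-2-oxooctahydro-2H-cyclohepta[b]furan-8-yl (2S)-2-methylbutanoate | C=C1C(=O)O[C@@H]2[C@H]1C[C@@H](O)[C@H](C)[C@@](O)(C(=O)/C=C/C)[C@H]2OC(=O)[C@@H](C)CC | target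

**Step count and risks**

Total step count: 13. Longest linear sequence: 12 steps (steps 1, 2, 4–13; step 3 is a one‑step branch).

Steps most likely to fail:

1. Step 12 (proposed new method). The silylated bridge may not open, or the bridge may be cleaved at C9 by an external nucleophile instead of at C6 by the internal ester; acid‑induced ketol rearrangement is a further risk. The fallback uses known reactions, sets out from 20 and comes back at 23. Me2BBr (CH2Cl2, −78 → 0 °C) should cleave the bridge by SN2 attack of bromide at C9, the less hindered and less deactivated carbon (inversion), and remove the tert‑butyl group, giving the ring‑opened bromo hydroxy acid F1 (any bromide added to the vinyl ketone is lost again on Et3N work‑up). Mitsunobu lactonisation (PPh3, DIAD, THF) should close the lactone with inversion at C6 to the bromo lactone F2. CsO2CH (18‑crown‑6, DMF) should displace bromide with a second inversion at C9 to the formate ester F3, and NaHCO3 in MeOH then frees the C9 alcohol, which is 23.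

2. Step 4 (key step). Possible failures are first bond formation at the remote α‑carbon of the furan (wrong regiochemistry), proton loss after the first bond (open‑chain furan alkylation instead of ring closure), and weak facial control by the alkoxy group. The fallback sets out from 4 and comes back at 7. 3‑Bromofuran (Brc1ccoc1) replaces 6; bromine is small and directs electrophiles firmly to the adjacent α‑carbon, so the cycloaddition should give the vinyl bromide cycloadduct F4. Negishi coupling of F4 with the Reformatsky reagent BrZnCH2CO2t‑Bu (Pd[P(t‑Bu)3]2, zerovalent palladium, THF) then installs the acetate arm and gives 7.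

3. Step 8. The hindered ketone may be enolised instead of attacked, or the α‑alkoxide may undergo base‑induced ketol isomerisation. The fallback avoids the free ketol, sets out from 9 and comes back at 13. The silyl enol ether 10 is brominated (NBS, THF, −78 °C, exo attack) to the axial α‑bromo ketone F5. Exo addition of 1‑lithio‑1‑methoxyallene gives a bromohydrin alkoxide that should close, trans‑diaxially, to the endo epoxide F6. CsO2CH (18‑crown‑6, DMF) should open the epoxide at the secondary carbon C5 from the exo face (trans‑diaxial, Fürst–Plattner) to the C5 formate ester F7, and K2CO3 in MeOH gives 13.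

**Further compounds**

F1 | step 12 | ring-opened bromo hydroxy acid: cycloheptane with C9–Br anti to the former bridge, free C6–OH syn to the C5 ester, free acrylic acid at C7 | C=C(C(=O)O)[C@@H]1C[C@H](Br)[C@H](C)[C@@](O)(C(=O)C=C)[C@@H](OC(=O)[C@@H](C)CC)[C@H]1O
F2 | step 12 | bromo lactone: 23 with bromine in place of the C9 hydroxyl, inverted at C9 | C=C1C(=O)O[C@@H]2[C@H]1C[C@H](Br)[C@H](C)[C@@](O)(C(=O)C=C)[C@H]2OC(=O)[C@@H](C)CC
F3 | step 12 | formate ester of 23 at the C9 hydroxyl | C=C1C(=O)O[C@@H]2[C@H]1C[C@@H](OC=O)[C@H](C)[C@@](O)(C(=O)C=C)[C@H]2OC(=O)[C@@H](C)CC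
F4 | step 4 | vinyl bromide cycloadduct: 7 with bromine in place of the CH2CO2t-Bu arm | O=C1C[C@H]2O[C@H](C=C2Br)[C@]1(C)OC(c1ccccc1)C(O[Si](CC)(CC)CC)c1ccccc1
F5 | step 8 | α-bromo ketone: 11 with axial bromine in place of the hydroxyl | O=C1[C@@H](Br)[C@H]2O[C@H](C[C@H]2CC(=O)OC(C)(C)C)[C@@H]1C
F6 | step 8 | endo epoxide spanning C1 and C5, with the 1-methoxyallenyl group exo on C1 | C=C=C(OC)[C@@]12O[C@@H]1[C@H]3O[C@H](C[C@H]3CC(=O)OC(C)(C)C)[C@@H]2C
F7 | step 8 | formate ester of 13 at the secondary (C5) hydroxyl | C=C=C(OC)[C@@]1(O)[C@@H](OC=O)[C@H]2O[C@H](C[C@H]2CC(=O)OC(C)(C)C)[C@@H]1C
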